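The plan rests on cutting the crowded C5–C10 fusion bond of ring B. C5 is α to C4, which can stand at the carboxyl level. C10 can be the far terminus of an allyl unit C10=C1–C2–O. Both ends therefore fit into a ten-membered lactone whose ring oxygen bridges C4 and C2. Ireland–Claisen rearrangement of its silyl ketene acetal forms C5–C10, shrinks the macrocycle to ring B, places the C4 and C1 arms cis, and relays the C2 carbinol configuration to C10 and C5, all in one operation. The precursor is the (2S,7R) E-alkenyl lactone bearing a C8 ethylene ketal and a C3 benzyl ether. Pinacol closure of ring A and two acylations complete the target.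

Key step: step 14

Remark: eudesmane numbering is used for every intermediate. α means the face of the bicycle opposite to H5 and the C10 methyl group.
Remark: C7 is assumed to need control before ring A is closed, because the equatorial isopropyl group decides which chair ring B adopts in the pinacol step. It is therefore set as R in step 2 and locked by the ketal.

Step 1
Reactants: 1 (R)-4-benzyl-1,3-oxazolidin-2-one; 2 3-methylbutanoyl chloride
Product: 3 (R)-4-benzyl-3-(3-methylbutanoyl)-1,3-oxazolidin-2-one
Conditions: n-BuLi, THF, −78 °C; then 2, −78 °C → 0 °C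
Reagents that add atoms: none
Why: N-acylation of the lithiated oxazolidinone with an acid chloride is the standard loading of an Evans auxiliary and creates no new stereocentre.

Step 2
Reactants: 3 (R)-4-benzyl-3-(3-methylbutanoyl)-1,3-oxazolidin-2-one; 4 methyl acrylate
Product: 5 methyl (4R)-4-{[(4R)-4-benzyl-2-oxo-1,3-oxazolidin-3-yl]carbonyl}-5-methylhexanoate
Conditions: TiCl3(OiPr) (from TiCl4 and Ti(OiPr)4), iPr2NEt, CH2Cl2, 0 °C; then 4, 0 °C
Reagents that add atoms: none
Why: Evans asymmetric Michael addition, in which the chelated Z titanium enolate is shielded on one face by the benzyl group so that acrylate bonds to the open face and sets C7 as R, and in which C7 is the only carbon able to act as nucleophile, so the C6–C7 bond forms without a regiochemical question.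

Step 3
Reactants: 5 methyl (4R)-4-{[(4R)-4-benzyl-2-oxo-1,3-oxazolidin-3-yl]carbonyl}-5-methylhexanoate
Product: 6 methyl (4R)-4-[(ethylsulfanyl)carbonyl]-5-methylhexanoate
Conditions: EtSH, n-BuLi, THF, 0 °C
Reagents that add atoms: ethanethiol, CCS
Why: Auxiliary cleavage by acyl transfer to thiolate, which attacks the exocyclic imide carbonyl much faster than the methyl ester and is too weakly basic to disturb C7.

Step 4
Reactants: 6 methyl (4R)-4-[(ethylsulfanyl)carbonyl]-5-methylhexanoate
Product: 7 methyl (4R)-4-formyl-5-methylhexanoate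
Conditions: Et3SiH, Pd/C, acetone, rt
Reagents that add atoms: none
Why: Fukuyama reduction of a thioester stops at the aldehyde under neutral conditions, spares the methyl ester and does not epimerise C7.

Step 5
Reactants: 7 methyl (4R)-4-formyl-5-methylhexanoate; 8 propargyl bromide
Product: 9 methyl (4R)-5-hydroxy-4-(propan-2-yl)oct-7-ynoate (both C8 carbinol epimers)
Conditions: Zn, THF–sat. aq. NH4Cl, 0 °C; crude product used at once
Reagents that add atoms: none
Why: Barbier propargylation, in which the allenylzinc species adds through its γ-carbon to the aldehyde only and gives the homopropargylic alcohol; the C8 carbinol centre is left uncontrolled because step 6 removes it, and the aqueous medium protonates the alkoxide before it can lactonise onto the C4 ester.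

Step 6
Reactants: 9 methyl (4R)-5-hydroxy-4-(propan-2-yl)oct-7-ynoate
Product: 10 methyl (4R)-5-oxo-4-(propan-2-yl)oct-7-ynoate
Conditions: Dess–Martin periodinane, CH2Cl2, 0 °C → rt
Reagents that add atoms: none
Why: Dess–Martin oxidation runs without base, which avoids the alkyne-to-allene shift of the β,γ-alkynyl ketone and any enolisation towards C7.

Step 7
Reactants: 10 methyl (4R)-5-oxo-4-(propan-2-yl)oct-7-ynoate
Product: 11 methyl (4R)-5-methyl-4-[2-(prop-2-yn-1-yl)-1,3-dioxolan-2-yl]hexanoate
Conditions: Me3SiOCH2CH2OSiMe3, Me3SiOTf (cat.), CH2Cl2, −78 °C → −20 °C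
Reagents that add atoms: 1,2-bis(trimethylsilyloxy)ethane, C[Si](C)(C)OCCO[Si](C)(C)C
Why: Noyori ketalisation is aprotic, cold and driven by formation of hexamethyldisiloxane, so the hindered C8 ketone is masked without the hot protic acid that could epimerise C7 or move the alkyne.

Step 8
Reactants: 11 methyl (4R)-5-methyl-4-[2-(prop-2-yn-1-yl)-1,3-dioxolan-2-yl]hexanoate
Product: 13 methyl (4R)-4-{2-[(2E)-3-iodo-2-methylprop-2-en-1-yl]-1,3-dioxolan-2-yl}-5-methylhexanoate, via alkenylalane 12 (not isolated)
Conditions: Me3Al, Cp2ZrCl2 (cat.), H2O (promoter), CH2Cl2, −25 °C; then I2, THF, −25 °C → 0 °C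
Reagents that add atoms: trimethylaluminium, C[Al](C)C; iodine, II
Why: Negishi zirconium-catalysed methylalumination adds CH3 (to C10) and aluminium (to C1) syn across the terminal alkyne, and iodinolysis with retention gives the E iodide with C9 trans to iodine; the water-accelerated low-temperature variant keeps Me3Al from attacking the ester or the ketal.

Step 9
Reactants: 13 methyl (4R)-4-{2-[(2E)-3-iodo-2-methylprop-2-en-1-yl]-1,3-dioxolan-2-yl}-5-methylhexanoate; 14 (benzyloxy)acetaldehyde
Product: 15 methyl (4R)-4-{2-[(2E)-5-(benzyloxy)-4-hydroxy-2-methylpent-2-en-1-yl]-1,3-dioxolan-2-yl}-5-methylhexanoate (both C2 carbinol epimers)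
Conditions: CrCl2, NiCl2 (cat.), DMSO, rt
Reagents that add atoms: none
Why: Nozaki–Hiyama–Kishi coupling forms C1–C2 by addition of an alkenylchromium species to the aldehyde only, tolerates ester and ketal and keeps the alkene geometry; the C2 centre forms without control and is erased in step 10.

Step 10
Reactants: 15 methyl (4R)-4-{2-[(2E)-5-(benzyloxy)-4-hydroxy-2-methylpent-2-en-1-yl]-1,3-dioxolan-2-yl}-5-methylhexanoate
Product: 16 methyl (4R)-4-{2-[(2E)-5-(benzyloxy)-2-methyl-4-oxopent-2-en-1-yl]-1,3-dioxolan-2-yl}-5-methylhexanoate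
Conditions: Dess–Martin periodinane, CH2Cl2, 0 °C → rt
Reagents that add atoms: none
Why: Dess–Martin oxidation of the allylic alcohol merges both epimers into one enone without moving or isomerising the trisubstituted alkene.

Step 11
Reactants: 16 methyl (4R)-4-{2-[(2E)-5-(benzyloxy)-2-methyl-4-oxopent-2-en-1-yl]-1,3-dioxolan-2-yl}-5-methylhexanoate
Product: 17 methyl (4R)-4-{2-[(2E,4S)-5-(benzyloxy)-4-hydroxy-2-methylpent-2-en-1-yl]-1,3-dioxolan-2-yl}-5-methylhexanoate
Conditions: (S)-1-methyl-3,3-diphenyltetrahydro-1H,3H-pyrrolo[1,2-c][1,3,2]oxazaborole ((S)-Me-CBS, cat.), catecholborane, toluene, −78 °C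
Reagents that add atoms: none
Why: Corey–Bakshi–Shibata reduction, in which the ketone binds the oxazaborolidine anti to its larger alkenyl arm so that hydride from the (S)-catalyst complex should reach the face giving the (2S) carbinol by 1,2-reduction only; any minor C2 epimer is a diastereomer (C7 is fixed) and can be removed by chromatography.

Step 12
Reactants: 17 methyl (4R)-4-{2-[(2E,4S)-5-(benzyloxy)-4-hydroxy-2-methylpent-2-en-1-yl]-1,3-dioxolan-2-yl}-5-methylhexanoate
Product: 18 (4R)-4-{2-[(2E,4S)-5-(benzyloxy)-4-hydroxy-2-methylpent-2-en-1-yl]-1,3-dioxolan-2-yl}-5-methylhexanoic acid (seco acid)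
Conditions: LiOH, THF–MeOH–H2O, rt; HCl to pH 4, 0 °C
Reagents that add atoms: lithium hydroxide, [Li+].[OH-]
Why: Saponification of the unhindered methyl ester leaves ketal, benzyl ether, allylic alcohol and both stereocentres untouched.

Step 13
Reactants: 18 seco acid
Product: 20 (7E,9S,14R)-9-[(benzyloxy)methyl]-7-methyl-14-(propan-2-yl)-1,4,10-trioxaspiro[4.9]tetradec-7-en-11-one (ten-membered lactone; 2S,7R in eudesmane numbering), via mixed anhydride 19 (not isolated)
Conditions: 2-methyl-6-nitrobenzoic anhydride, DMAP, CH2Cl2, rt, slow addition of 18 at high dilution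
Reagents that add atoms: 2-methyl-6-nitrobenzoic anhydride, Cc1cccc([N+](=O)[O-])c1C(=O)OC(=O)c1c(C)cccc1[N+](=O)[O-] (atoms in 19 only)
Why: Shiina macrolactonisation activates the acid at room temperature and closes the acyl–O2 bond with retention at C2, while slow addition favours ring closure over oligomerisation and the ketal carbon and branched C7 pre-bend the chain (gem-dialkyl effect).

Step 14
Reactants: 20 ten-membered (2S,7R) E-alkenyl lactone
Product: 23 (6R,8S,9S)-9-[(1E)-3-(benzyloxy)prop-1-en-1-yl]-9-methyl-6-(propan-2-yl)-1,4-dioxaspiro[4.5]decane-8-carboxylic acid (ring B acid; 5S,7R,10S), via silyl ketene acetal 21 (not isolated), via silyl ester 22 (not isolated)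
Conditions: LiN(iPr)2, THF, −78 °C; t-BuMe2SiCl, DMPU, −78 °C → rt; toluene, 105 °C; then LiOH, THF–H2O, rt; HCl to pH 4
Reagents that add atoms: tert-butyldimethylsilyl chloride, CC(C)(C)[Si](C)(C)Cl (atoms in 21 and 22 only)
Why: Kinetic deprotonation at C5 in plain THF and O-silylation give 21, in which C6 and the ring oxygen lie on the same side of C4=C5 (the geometry preferred both by the cyclic deprotonation transition state and by the ring), and heating starts a concerted suprafacial [3,3] shift over C5=C4–O–C2–C1=C10 that makes C5–C10 and breaks C2–O. The closest known reaction type is the ester-enolate Claisen contraction of medium and large lactones that carry an alkene next to the ring oxygen, which gives carbocycles with neighbouring cis carboxyl and alkenyl groups. Ring B is closed by transannular bonding across the ten-membered ring (a four-atom contraction, ten to six), the C6–C9 chain supplying the other four ring atoms. Because C6 is pseudo-axial on C5 and C9 pseudo-equatorial on C10, only a chair-like six-centre array brings the ends of this short bridge together, and that array leaves C4 and C1 on one face of ring B, which fixes C5 relative to C10. The absolute sense at C10, and through it at C5, comes from the (2S) carbinol: allylic 1,3-strain with the C10 methyl group, which is cis to C2, keeps H2 inside and the CH2OBn arm outside, so a single alkene face is attacked and C1=C2 emerges E. The selectivities required are enol geometry, chair over boat and alkene face; they are secured by enolisation before any polar cosolvent is added, by the E alkene with its short tether and by the C2 configuration, while the C8 ketal removes the only competing acidic site.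

Step 15
Reactants: 23 ring B acid
Product: 24 (6R,8S,9R)-9-(3-hydroxypropyl)-9-methyl-6-(propan-2-yl)-1,4-dioxaspiro[4.5]decane-8-carboxylic acid
Conditions: H2 (1 atm), Pd/C, EtOAc–EtOH, rt
Reagents that add atoms: none
Why: Heterogeneous catalytic hydrogenation saturates the disubstituted C1=C2 alkene and then cleaves the benzylic C–O bond by hydrogenolysis, so one operation gives the C1–C3 chain with free O3 while ketal, acid and stereocentres stay inert.

Step 16
Reactants: 24 hydroxy acid
Product: 25 1-[(6R,8S,9R)-9-(3-hydroxypropyl)-9-methyl-6-(propan-2-yl)-1,4-dioxaspiro[4.5]decan-8-yl]ethan-1-one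
Conditions: MeLi (excess), THF, 0 °C → rt; inverse quench into cold aq. NH4Cl
Reagents that add atoms: methyllithium, [Li]C
Why: Addition of an organolithium to a lithium carboxylate gives a geminal dialkoxide that collapses to the methyl ketone only on quenching, so over-addition is avoided, and the cold buffered quench protects C5 from epimerisation.

Step 17
Reactants: 25 hydroxy ketone
Product: 26 3-[(6R,8S,9R)-8-acetyl-9-methyl-6-(propan-2-yl)-1,4-dioxaspiro[4.5]decan-9-yl]propanal
Conditions: Dess–Martin periodinane, CH2Cl2, 0 °C → rt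
Reagents that add atoms: none
Why: Dess–Martin oxidation takes the primary alcohol to the C3 aldehyde under non-basic conditions that leave C5 and the ketal alone.

Step 18
Reactants: 26 keto aldehyde
Product: 28 (3R,4S,5S,7R,10R)-3α,4α-dihydroxy-5βH-eudesman-8-one, via diol ketal 27 (not isolated)
Conditions: SmI2, THF, −78 °C → 0 °C; then 1 M HCl, rt
Reagents that add atoms: water, O
Why: Samarium diiodide pinacol cyclisation, in which the aldehyde ketyl adds to the C4 ketone through a chair-like six-membered array with one samarium ion bridging both oxygens (hence the cis diol), the C4 methyl group equatorial, O4 axial and ring B held in the chair that keeps the C7 isopropyl group equatorial, which together direct both oxygens to the α face (3R,4S); aqueous acid in the same flask then hydrolyses the ketal, and C7 is unchanged because the equatorial 7β-isopropyl ketone is the more stable epimer of this cis-decalin.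

Step 19
Reactants: 29 angelic acid
Product: 30 (2Z)-2-methylbut-2-en-1-ol
Conditions: LiAlH4, Et2O, 0 °C → rt
Reagents that add atoms: none
Why: Hydride reduction of the unsaturated acid gives the allylic alcohol with the Z geometry preserved.

Step 20
Reactants: 30 (2Z)-2-methylbut-2-en-1-ol
Product: 31 [(2R,3S)-2,3-dimethyloxiran-2-yl]methanol
Conditions: Ti(OiPr)4 (cat.), D-(−)-diethyl tartrate (cat.), t-BuOOH, 4 Å MS, CH2Cl2, −20 °C
Reagents that add atoms: tert-butyl hydroperoxide, CC(C)(C)OO
Why: Sharpless asymmetric epoxidation transfers oxygen syn to the face selected by the D-(−)-tartrate ligand, which sets both epoxide carbons at once, and the Z alkene fixes the CH2OH and C3 methyl groups cis.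

Step 21
Reactants: 31 [(2R,3S)-2,3-dimethyloxiran-2-yl]methanol
Product: 32 (2S,3S)-2,3-dimethyloxirane-2-carboxylic acid
Conditions: RuCl3 (cat.), NaIO4, MeCN–EtOAc–H2O, 0 °C → rt
Reagents that add atoms: water, O
Why: Ruthenium-catalysed periodate oxidation converts epoxy alcohols directly into glycidic acids without opening the oxirane, and the change of the C2 descriptor from R to S is only a priority change.

Step 22
Reactants: 28 keto diol; 32 (2S,3S)-2,3-dimethyloxirane-2-carboxylic acid
Product: 34 (3R,4S,5S,7R,10R)-4α-hydroxy-8-oxo-5βH-eudesman-3α-yl (2S,3S)-2,3-dimethyloxirane-2-carboxylate, via mixed anhydride 33 (not isolated)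
Conditions: 2,4,6-Cl3C6H2COCl, Et3N, toluene, rt; then 28, DMAP, rt
Reagents that add atoms: 2,4,6-trichlorobenzoyl chloride, O=C(Cl)c1c(Cl)cc(Cl)cc1Cl (atoms in 33 only)
Why: Yamaguchi esterification acylates only the equatorial secondary 3α-hydroxyl, the axial tertiary 4α-hydroxyl being far too hindered, leaves both epoxide carbons untouched, and by filling O3 first removes any free hydroxyl to which a C4 acetate could later migrate.

Step 23
Reactants: 34 hydroxy ester
Product: 35 target, (1S,2R,4aR,7R,8aS)-1-acetoxy-1,4a-dimethyl-6-oxo-7-(propan-2-yl)decahydronaphthalen-2-yl (2S,3S)-2,3-dimethyloxirane-2-carboxylate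
Conditions: Ac2O (excess), DMAP, Et3N, CH2Cl2, 40 °C
Reagents that add atoms: acetic anhydride, CC(=O)OC(C)=O
Why: DMAP-catalysed acyl transfer (Steglich-type acetylation) with excess anhydride is the standard esterification of tertiary alcohols, touches no stereocentre, and the only epimerisable centre, C7, already holds its more stable configuration.

Compound list
1 | (R)-4-benzyl-1,3-oxazolidin-2-one | O=C1N[C@H](Cc2ccccc2)CO1 | starting material
2 | 3-methylbutanoyl chloride | CC(C)CC(=O)Cl | starting material
3 | (R)-4-benzyl-3-(3-methylbutanoyl)-1,3-oxazolidin-2-one | CC(C)CC(=O)N1[C@H](Cc2ccccc2)COC1=O | intermediate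
4 | methyl acrylate | C=CC(=O)OC | starting material
5 | methyl (4R)-4-{[(4R)-4-benzyl-2-oxo-1,3-oxazolidin-3-yl]carbonyl}-5-methylhexanoate | COC(=O)CC[C@H](C(C)C)C(=O)N1[C@H](Cc2ccccc2)COC1=O | intermediate
6 | methyl (4R)-4-[(ethylsulfanyl)carbonyl]-5-methylhexanoate | COC(=O)CC[C@H](C(C)C)C(=O)SCC | intermediate
7 | methyl (4R)-4-formyl-5-methylhexanoate | COC(=O)CC[C@H](C(C)C)C=O | intermediate
8 | propargyl bromide | C#CCBr | starting material
9 | methyl (4R)-5-hydroxy-4-(propan-2-yl)oct-7-ynoate, both carbinol epimers | COC(=O)CC[C@H](C(C)C)C(O)CC#C | intermediate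
10 | methyl (4R)-5-oxo-4-(propan-2-yl)oct-7-ynoate | COC(=O)CC[C@H](C(C)C)C(=O)CC#C | intermediate
11 | methyl (4R)-5-methyl-4-[2-(prop-2-yn-1-yl)-1,3-dioxolan-2-yl]hexanoate | COC(=O)CC[C@H](C(C)C)C1(CC#C)OCCO1 | intermediate
12 | (E)-alkenyl(dimethyl)alane from 11 | COC(=O)CC[C@H](C(C)C)C1(C/C(C)=C/[Al](C)C)OCCO1 | intermediate
13 | methyl (4R)-4-{2-[(2E)-3-iodo-2-methylprop-2-en-1-yl]-1,3-dioxolan-2-yl}-5-methylhexanoate | COC(=O)CC[C@H](C(C)C)C1(C/C(C)=C/I)OCCO1 | intermediate
14 | (benzyloxy)acetaldehyde | O=CCOCc1ccccc1 | starting material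
15 | methyl (4R)-4-{2-[(2E)-5-(benzyloxy)-4-hydroxy-2-methylpent-2-en-1-yl]-1,3-dioxolan-2-yl}-5-methylhexanoate, both carbinol epimers | COC(=O)CC[C@H](C(C)C)C1(C/C(C)=C/C(O)COCc2ccccc2)OCCO1 | intermediate
16 | methyl (4R)-4-{2-[(2E)-5-(benzyloxy)-2-methyl-4-oxopent-2-en-1-yl]-1,3-dioxolan-2-yl}-5-methylhexanoate | COC(=O)CC[C@H](C(C)C)C1(C/C(C)=C/C(=O)COCc2ccccc2)OCCO1 | intermediate
17 | methyl (4R)-4-{2-[(2E,4S)-5-(benzyloxy)-4-hydroxy-2-methylpent-2-en-1-yl]-1,3-dioxolan-2-yl}-5-methylhexanoate | COC(=O)CC[C@H](C(C)C)C1(C/C(C)=C/[C@H](O)COCc2ccccc2)OCCO1 | intermediate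
18 | (4R)-4-{2-[(2E,4S)-5-(benzyloxy)-4-hydroxy-2-methylpent-2-en-1-yl]-1,3-dioxolan-2-yl}-5-methylhexanoic acid | OC(=O)CC[C@H](C(C)C)C1(C/C(C)=C/[C@H](O)COCc2ccccc2)OCCO1 | intermediate
19 | mixed anhydride of 18 with 2-methyl-6-nitrobenzoic acid | Cc1cccc([N+](=O)[O-])c1C(=O)OC(=O)CC[C@H](C(C)C)C1(C/C(C)=C/[C@H](O)COCc2ccccc2)OCCO1 | intermediate
20 | (7E,9S,14R)-9-[(benzyloxy)methyl]-7-methyl-14-(propan-2-yl)-1,4,10-trioxaspiro[4.9]tetradec-7-en-11-one | O=C1CC[C@H](C(C)C)C2(OCCO2)C/C(C)=C/[C@@H](COCc3ccccc3)O1 | intermediate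
21 | tert-butyldimethylsilyl ketene acetal of 20 (C6 cis to the ring oxygen) | CC(C)(C)[Si](C)(C)O/C1=C/C[C@H](C(C)C)C2(OCCO2)C/C(C)=C/[C@@H](COCc3ccccc3)O1 | intermediate
22 | tert-butyldimethylsilyl ester of 23 | CC(C)(C)[Si](C)(C)OC(=O)[C@H]1C[C@H](C(C)C)C2(OCCO2)C[C@@]1(C)/C=C/COCc3ccccc3 | intermediate
23 | (6R,8S,9S)-9-[(1E)-3-(benzyloxy)prop-1-en-1-yl]-9-methyl-6-(propan-2-yl)-1,4-dioxaspiro[4.5]decane-8-carboxylic acid | OC(=O)[C@H]1C[C@H](C(C)C)C2(OCCO2)C[C@@]1(C)/C=C/COCc3ccccc3 | intermediate
24 | (6R,8S,9R)-9-(3-hydroxypropyl)-9-methyl-6-(propan-2-yl)-1,4-dioxaspiro[4.5]decane-8-carboxylic acid | OC(=O)[C@H]1C[C@H](C(C)C)C2(OCCO2)C[C@@]1(C)CCCO | intermediate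
25 | 1-[(6R,8S,9R)-9-(3-hydroxypropyl)-9-methyl-6-(propan-2-yl)-1,4-dioxaspiro[4.5]decan-8-yl]ethan-1-one | CC(=O)[C@H]1C[C@H](C(C)C)C2(OCCO2)C[C@@]1(C)CCCO | intermediate
26 | 3-[(6R,8S,9R)-8-acetyl-9-methyl-6-(propan-2-yl)-1,4-dioxaspiro[4.5]decan-9-yl]propanal | CC(=O)[C@H]1C[C@H](C(C)C)C2(OCCO2)C[C@@]1(C)CCC=O | intermediate
27 | (3R,4S,5S,7R,10R)-3α,4α-dihydroxy-5βH-eudesman-8-one ethylene ketal | O[C@]1(C)[C@H](O)CC[C@]2(C)CC3(OCCO3)[C@@H](C(C)C)C[C@@H]21 | intermediate
28 | (3R,4S,5S,7R,10R)-3α,4α-dihydroxy-5βH-eudesman-8-one | O[C@]1(C)[C@H](O)CC[C@]2(C)CC(=O)[C@@H](C(C)C)C[C@@H]21 | intermediate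
29 | angelic acid | C/C=C(/C)C(=O)O | starting material
30 | (2Z)-2-methylbut-2-en-1-ol | C/C=C(/C)CO | intermediate
31 | [(2R,3S)-2,3-dimethyloxiran-2-yl]methanol | OC[C@@]1(C)O[C@H]1C | intermediate
32 | (2S,3S)-2,3-dimethyloxirane-2-carboxylic acid | OC(=O)[C@@]1(C)O[C@H]1C | intermediate
33 | mixed anhydride of 32 with 2,4,6-trichlorobenzoic acid | O=C(OC(=O)[C@@]1(C)O[C@H]1C)c1c(Cl)cc(Cl)cc1Cl | intermediate
34 | (3R,4S,5S,7R,10R)-4α-hydroxy-8-oxo-5βH-eudesman-3α-yl (2S,3S)-2,3-dimethyloxirane-2-carboxylate | O[C@]1(C)[C@H](OC(=O)[C@@]2(C)O[C@H]2C)CC[C@]2(C)CC(=O)[C@@H](C(C)C)C[C@@H]21 | intermediate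
35 | (1S,2R,4aR,7R,8aS)-1-acetoxy-1,4a-dimethyl-6-oxo-7-(propan-2-yl)decahydronaphthalen-2-yl (2S,3S)-2,3-dimethyloxirane-2-carboxylate | CC(=O)O[C@]1(C)[C@H](OC(=O)[C@@]2(C)O[C@H]2C)CC[C@]2(C)CC(=O)[C@@H](C(C)C)C[C@@H]21 | target

Total step count: 23.
Longest linear sequence: 20 steps (steps 1–18, 22 and 23). Steps 19–21 form the side branch to the epoxy acid.

Steps most likely to fail

Step 14 (key step).
- What may go wrong: the lactone enolate may fragment or be silylated on carbon.
- The silyl ketene acetal may hydrolyse or decompose before the shift occurs. The shift is slowed because the forming chair of ring B carries the isopropyl group axial.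
- Some material may leak through the opposite ketene acetal geometry, which would erode the cis relationship.
- Fallback: replace the silyl ketene acetal by a carbon-substituted enol ether and use the aliphatic Claisen rearrangement.
- Setting out from 20, enolisation with KN(SiMe3)2 and trapping with (PhO)2P(O)Cl should give the ketene acetal diphenyl phosphate F3.
- Cross-coupling of F3 with Me2Zn under Pd(PPh3)4 should give the ten-membered cyclic methyl enol ether F4.
- Heating F4 in xylene should contract the ring through the same chair to the alkenyl methyl ketone F5.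
- Hydrogenation of F5 over Pd/C saturates C1=C2 and removes the benzyl group. The route is rejoined at 25, with 23, 24 and the methyllithium step bypassed.

Step 13.
- What may go wrong: intermolecular acylation (growth of diolide and oligomers) may outrun closure of the strained ten-membered ring, or the hindered allylic hydroxyl may be acylated too slowly.
- Fallback: form the C2–O bond instead of the acyl–O bond, by activating the alcohol.
- Setting out from 16, reduction with the (R)-enantiomer of the oxazaborolidine and catecholborane should give the (2R)-hydroxy ester F1.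
- LiOH should then give the (2R)-seco acid F2.
- Mitsunobu macrolactonisation of F2 (PPh3, DIAD, toluene, high dilution) lets the carboxylate displace the activated oxygen at C2 with inversion. The route is rejoined at 20.

Step 18.
- What may go wrong: facial selectivity may be poor, since the closures on the α and β faces differ mainly through the isopropyl anchor.
- Non-chelated coupling would lead to a trans diol.
- The aldehyde may simply be reduced.
- Fallback: close ring A as an alkene and add both oxygens afterwards.
- Setting out from 26, intramolecular McMurry coupling (TiCl3(DME)1.5, Zn(Cu), DME, reflux) should give the cis-fused eudesm-3-ene ketal F6.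
- Woodward cis-hydroxylation of F6 (I2, AgOAc, moist AcOH) places both oxygens on the face opposite to the one iodine attacks first. Iodine should attack the open β face, so the oxygens arrive on the α face.
- With loss of the ketal in the wet acid, this should give the 4α-acetoxy-3α-hydroxy ketone F7.
- Methanolysis of F7 (K2CO3, MeOH) rejoins the route at 28.

Further compounds
F1 | step 13 | methyl (4R)-4-{2-[(2E,4R)-5-(benzyloxy)-4-hydroxy-2-methylpent-2-en-1-yl]-1,3-dioxolan-2-yl}-5-methylhexanoate | COC(=O)CC[C@H](C(C)C)C1(C/C(C)=C/[C@@H](O)COCc2ccccc2)OCCO1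
F2 | step 13 | (4R)-4-{2-[(2E,4R)-5-(benzyloxy)-4-hydroxy-2-methylpent-2-en-1-yl]-1,3-dioxolan-2-yl}-5-methylhexanoic acid | OC(=O)CC[C@H](C(C)C)C1(C/C(C)=C/[C@@H](O)COCc2ccccc2)OCCO1
F3 | step 14 | ketene acetal diphenyl phosphate of lactone 20 | O=P(Oc1ccccc1)(Oc1ccccc1)O/C1=C/C[C@H](C(C)C)C2(OCCO2)C/C(C)=C/[C@@H](COCc3ccccc3)O1
F4 | step 14 | ten-membered cyclic enol ether with a methyl group on C4 | C/C1=C/C[C@H](C(C)C)C2(OCCO2)C/C(C)=C/[C@@H](COCc3ccccc3)O1
F5 | step 14 | 1-{(6R,8S,9S)-9-[(1E)-3-(benzyloxy)prop-1-en-1-yl]-9-methyl-6-(propan-2-yl)-1,4-dioxaspiro[4.5]decan-8-yl}ethan-1-one | CC(=O)[C@H]1C[C@H](C(C)C)C2(OCCO2)C[C@@]1(C)/C=C/COCc3ccccc3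
F6 | step 18 | (5S,7R,10R)-5βH-eudesm-3-en-8-one ethylene ketal | CC1=CCC[C@]2(C)CC3(OCCO3)[C@@H](C(C)C)C[C@@H]21
F7 | step 18 | (3R,4S,5S,7R,10R)-4α-acetoxy-3α-hydroxy-5βH-eudesman-8-one | CC(=O)O[C@]1(C)[C@H](O)CC[C@]2(C)CC(=O)[C@@H](C(C)C)C[C@@H]21
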